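The benzo ring is built last. In the target, ring C3a–C4–C5–C6–C7–C7a carries only O1 (on C7a), C3 (on C3a) and the side chain on C5. It can therefore be cut into three alkynes: an ynol ether (C7a≡C7), a propargylic alkyne (C3a≡C4) and a chain-bearing terminal alkyne (C5≡C6). One ruthenium-catalysed [2+2+2] cycloaddition forms C3a–C7a, C4–C5 and C6–C7, closing the benzene ring and the dihydrofuran ring O1–C2–C3–C3a–C7a together. Its precursor is an acyclic anti 1,6-diyne whose O1–C2–C3 tether already holds both stereocentres. A triethylsilyl cap on C7 directs the chain to C5.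

Key step: step 10

Remark (numbering, configuration): benzofuran numbering is used for all intermediates, acyclic ones included. The target is the trans (2S,3S) isomer. The C3 descriptor is R with a CH2O substituent and S with a C=O substituent, with no change in space.
Remark (design of the precursor): the butyllithium needed to make the ynol ether would also metalate a free C4–H alkyne, so a silyl cap could not be placed on C7 alone. The propargylic alkyne is therefore carried as its trimethylsilyl derivative, the ynol ether terminus receives the sturdier triethylsilyl group, and mild methanolysis then frees only C4–H. The C3 oxymethyl group is protected as its triisopropylsilyl ether, because a smaller silyl ether could migrate to the neighbouring potassium alkoxide in step 7.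
Assumption: in step 3 the CH2OTIPS group takes the place of the methyl group of 4-silylbut-3-yn-2-ones, so the usual sense of induction holds.

Step 1
Reactants: 1 methyl glycolate
Product: 2 methyl 2-[(triisopropylsilyl)oxy]acetate
Conditions: TIPSCl, imidazole, DMF, rt
Reagents that add atoms: chlorotriisopropylsilane, CC(C)[Si](Cl)(C(C)C)C(C)C
Why: Routine silylation of a primary alcohol, with the bulky silyl group chosen so that it stays on this oxygen under the strongly basic conditions of step 7.

Step 2
Reactants: 2 methyl 2-[(triisopropylsilyl)oxy]acetate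
Product: 3 1-[(triisopropylsilyl)oxy]-4-(trimethylsilyl)but-3-yn-2-one
Conditions: Me3SiC≡CH, n-BuLi, THF, −78 °C; BF3·OEt2; then 2, −78 °C; aqueous work-up
Reagents that add atoms: ethynyltrimethylsilane, C#C[Si](C)(C)C
Why: Yamaguchi-type acylation of a lithium acetylide by an ester in the presence of BF3·OEt2 should stop at the ynone, because the boron-bound tetrahedral adduct persists until the quench.

Step 3
Reactants: 3 1-[(triisopropylsilyl)oxy]-4-(trimethylsilyl)but-3-yn-2-one
Product: 4 (S)-1-[(triisopropylsilyl)oxy]-4-(trimethylsilyl)but-3-yn-2-ol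
Conditions: Ru[(R,R)-TsDPEN](p-cymene) (1–2 mol %), i-PrOH, rt
Reagents that add atoms: none
Why: In this Noyori asymmetric transfer hydrogenation of an alkynyl ketone the catalyst tells the alkynyl π-substituent from the sp3 CH2OTIPS group, so the (R,R)-complex should set the carbinol centre in the spatial sense of the (R)-4-silylbut-3-yn-2-ols, which here reads (S) only because CH2O outranks alkynyl.

Step 4
Reactants: 4 (S)-1-[(triisopropylsilyl)oxy]-4-(trimethylsilyl)but-3-yn-2-ol
Product: 5 (S)-1-[(triisopropylsilyl)oxy]-4-(trimethylsilyl)but-3-yn-2-yl methanesulfonate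
Conditions: MsCl, Et3N, CH2Cl2, −78 → −20 °C
Reagents that add atoms: methanesulfonyl chloride, CS(=O)(=O)Cl
Why: O-Sulfonylation leaves the C–O bond intact, so the configuration is retained.

Step 5
Reactants: 6 4-hydroxybenzaldehyde
Product: 7 4-(methoxymethoxy)benzaldehyde
Conditions: MOMCl, i-Pr2NEt, CH2Cl2, 0 °C → rt
Reagents that add atoms: chloromethyl methyl ether, COCCl
Why: MOM protection (O-alkylation of the phenol) gives an acetal that tolerates organozinc, KH, butyllithium, fluoride and the ruthenium catalyst.

Step 6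
Reactants: 5 (S)-1-[(triisopropylsilyl)oxy]-4-(trimethylsilyl)but-3-yn-2-yl methanesulfonate; 7 4-(methoxymethoxy)benzaldehyde
Product: 9 (1S,2R)-1-[4-(methoxymethoxy)phenyl]-2-{[(triisopropylsilyl)oxy]methyl}-4-(trimethylsilyl)but-3-yn-1-ol (anti), via allenylzinc mesylate 8 (not isolated)
Conditions: Pd(OAc)2 (5 mol %), PPh3 (5 mol %), Et2Zn (3 equiv), THF, −78 → −20 °C; aq NH4Cl
Reagents that add atoms: none
Why: Marshall propargylation: Pd(0) displaces the mesylate in an anti SN2′ sense, diethylzinc transmetalates to the configurationally defined allenylzinc 8, and 8 adds to 7 through a cyclic SE2′ transition state, so that C3 is set by chirality transfer (net inversion at the former carbinol carbon) and C2 by the anti preference of that transition state, in which the aryl group avoids the CH2OTIPS substituent; the minor syn isomer has to be removed by chromatography, because it would feed the enantiomeric series once C3 becomes epimerisable.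

Step 7
Reactants: 9 (1S,2R)-1-[4-(methoxymethoxy)phenyl]-2-{[(triisopropylsilyl)oxy]methyl}-4-(trimethylsilyl)but-3-yn-1-ol
Product: 12 triethyl[({(1S,2R)-1-[4-(methoxymethoxy)phenyl]-2-{[(triisopropylsilyl)oxy]methyl}-4-(trimethylsilyl)but-3-yn-1-yl}oxy)ethynyl]silane, via dichlorovinyl ether 10 (not isolated), via lithium alkoxyacetylide 11 (not isolated)
Conditions: KH, THF, 0 °C (brief); Cl2C=CHCl, −78 °C → rt; n-BuLi (2.5 equiv), −78 → −40 °C; Et3SiCl, −78 → 0 °C; aq NaHCO3; Et3N-deactivated silica, kept at or below rt
Reagents that add atoms: trichloroethylene, ClC=C(Cl)Cl; chlorotriethylsilane, CC[Si](Cl)(CC)CC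
Why: Greene's one-pot ynol ether synthesis: the potassium alkoxide adds to dichloroacetylene released from trichloroethylene, butyllithium converts dichlorovinyl ether 10 by elimination and Cl/Li exchange into acetylide 11, and 11 is silylated on carbon; the C2–O bond is never broken, the trimethylsilyl group keeps the other alkyne from being metalated, and the triisopropylsilyl ether is too hindered for O-to-O migration.

Step 8
Reactants: 12 triethyl[({(1S,2R)-1-[4-(methoxymethoxy)phenyl]-2-{[(triisopropylsilyl)oxy]methyl}-4-(trimethylsilyl)but-3-yn-1-yl}oxy)ethynyl]silane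
Product: 13 triethyl[({(1S,2R)-1-[4-(methoxymethoxy)phenyl]-2-{[(triisopropylsilyl)oxy]methyl}but-3-yn-1-yl}oxy)ethynyl]silane
Conditions: K2CO3 (0.2 equiv), MeOH–THF, 0 °C, stopped as soon as 12 is consumed
Reagents that add atoms: none
Why: Base-catalysed methanolysis of alkynylsilanes is governed by the bulk at silicon, so the trimethylsilyl group should leave well before the triethylsilyl group, while the ynol ether, silyl ether and acetal functions are inert to carbonate.

Step 9
Reactants: 14 pent-4-ynoic acid
Product: 16 N-methoxy-N-methylpent-4-ynamide, via acyl imidazole 15 (not isolated)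
Conditions: CDI, CH2Cl2, rt; then MeNHOMe·HCl, rt
Reagents that add atoms: N,O-dimethylhydroxylamine hydrochloride, CNOC.Cl
Why: Weinreb amide formation through the acyl imidazole is a mild amide coupling that leaves the terminal alkyne untouched.

Step 10
Reactants: 13 triethyl[({(1S,2R)-1-[4-(methoxymethoxy)phenyl]-2-{[(triisopropylsilyl)oxy]methyl}but-3-yn-1-yl}oxy)ethynyl]silane; 16 N-methoxy-N-methylpent-4-ynamide
Product: 17 N-methoxy-3-[(2S,3R)-2-[4-(methoxymethoxy)phenyl]-7-(triethylsilyl)-3-{[(triisopropylsilyl)oxy]methyl}-2,3-dihydro-1-benzofuran-5-yl]-N-methylpropanamide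
Conditions: Cp*RuCl(cod) (5 mol %), 16 (3 equiv), ClCH2CH2Cl, rt, Ar; 13 added slowly by syringe pump
Reagents that add atoms: none
Why: Cp*RuCl binds both alkynes of 13 and couples them oxidatively to a bicyclic ruthenacyclopentadiene (C3a–C7a formed), after which alkyne 16 coordinates and inserts, and reductive elimination from the seven-membered ruthenacycle forms C4–C5 and C6–C7 and releases the arene. The closest known reactions are the Cp*RuCl(cod)-catalysed [2+2+2] cycloadditions of unsymmetrical 1,6-diynes with terminal alkynes and the rhodium-catalysed versions whose tether starts at an ynamide nitrogen (giving indolines) or at an aryl ynol ether oxygen (giving dibenzofurans), so that only the sp3 O1–C2–C3 tether on an alkyl ynol ether is new to this molecule. The dihydrofuran ring O1–C2–C3–C3a–C7a closes in the oxidative coupling as the five-membered ring fused to the metallacycle, the geometry for which three-atom tethers are ideal, and the benzene ring closes in the final reductive elimination. No stereocentre is created, and C2 and C3 are spectators because the medium is neutral, the temperature is ambient and H–C3 is merely propargylic. The step needs regioselectivity (chain on C5, not C6) and cross-selectivity: the triethylsilyl group on C7 lets only the unsubstituted carbon of 16 bond next to it, which puts the chain meta to silicon, and the same cap, the excess of 16 and the slow addition of 13 hold back self-coupling of the diyne. Room temperature is essential, since a secondary benzylic ynol ether can lose a ketene by a retro-ene path or undergo a [3,3] shift when heated.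

Step 11
Reactants: 17 N-methoxy-3-[(2S,3R)-2-[4-(methoxymethoxy)phenyl]-7-(triethylsilyl)-3-{[(triisopropylsilyl)oxy]methyl}-2,3-dihydro-1-benzofuran-5-yl]-N-methylpropanamide
Product: 18 3-[(2S,3R)-3-(hydroxymethyl)-2-[4-(methoxymethoxy)phenyl]-2,3-dihydro-1-benzofuran-5-yl]-N-methoxy-N-methylpropanamide
Conditions: TBAF·3H2O (6 equiv), DMF, rt, then 80 °C
Reagents that add atoms: none
Why: Fluoride-induced desilylation should cleave the Si–O bond at room temperature and, on heating, protodesilylate the arylsilane, whose developing negative charge at C7 is stabilised inductively by the adjacent O1; at this stage neither C2 nor C3 carries an acidic hydrogen.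

Step 12
Reactants: 18 3-[(2S,3R)-3-(hydroxymethyl)-2-[4-(methoxymethoxy)phenyl]-2,3-dihydro-1-benzofuran-5-yl]-N-methoxy-N-methylpropanamide
Product: 19 3-[(2S,3S)-3-formyl-2-[4-(methoxymethoxy)phenyl]-2,3-dihydro-1-benzofuran-5-yl]-N-methoxy-N-methylpropanamide
Conditions: TEMPO (10 mol %), PhI(OAc)2, CH2Cl2, rt; used crude
Reagents that add atoms: none
Why: TEMPO/PhI(OAc)2 oxidation stops at the aldehyde without any base, and the trans aldehyde is also the thermodynamic epimer, so C3 is not endangered.

Step 13
Reactants: 20 4-bromoresorcinol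
Product: 21 1-bromo-2,4-bis(methoxymethoxy)benzene
Conditions: MOMCl (2.5 equiv), i-Pr2NEt, CH2Cl2, 0 °C → rt
Reagents that add atoms: chloromethyl methyl ether, COCCl
Why: Double MOM protection gives ethers that cannot migrate to an ortho carbanion and that stabilise the derived aryllithium by chelation.

Step 14
Reactants: 19 3-[(2S,3S)-3-formyl-2-[4-(methoxymethoxy)phenyl]-2,3-dihydro-1-benzofuran-5-yl]-N-methoxy-N-methylpropanamide; 21 1-bromo-2,4-bis(methoxymethoxy)benzene
Product: 23 1-[2,4-bis(methoxymethoxy)phenyl]-3-[(2S,3R)-3-{[2,4-bis(methoxymethoxy)phenyl](hydroxy)methyl}-2-[4-(methoxymethoxy)phenyl]-2,3-dihydro-1-benzofuran-5-yl]propan-1-one (both carbinol epimers), via aryllithium 22 (not isolated)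
Conditions: 21 (3.3 equiv), n-BuLi (3.1 equiv), THF, −78 °C; then 19 added to 22, −78 → −40 °C; aq NH4Cl
Reagents that add atoms: none
Why: Bromine–lithium exchange followed by 1,2-addition to the aldehyde and Weinreb ketone synthesis in one operation; adding 19 to excess 22 at −78 °C should turn the enolisable aldehyde into its alkoxide faster than it is deprotonated, expulsion of O1 would be the reverse of a 5-endo-trig closure and is stereoelectronically poor, the chelated amide adduct prevents over-addition, and the new carbinol centre is erased in step 15.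

Step 15
Reactants: 23 1-[2,4-bis(methoxymethoxy)phenyl]-3-[(2S,3R)-3-{[2,4-bis(methoxymethoxy)phenyl](hydroxy)methyl}-2-[4-(methoxymethoxy)phenyl]-2,3-dihydro-1-benzofuran-5-yl]propan-1-one
Product: 24 1-[2,4-bis(methoxymethoxy)phenyl]-3-[(2S,3S)-3-[2,4-bis(methoxymethoxy)benzoyl]-2-[4-(methoxymethoxy)phenyl]-2,3-dihydro-1-benzofuran-5-yl]propan-1-one
Conditions: Dess–Martin periodinane, CH2Cl2, 0 °C → rt
Reagents that add atoms: none
Why: Dess–Martin oxidation of the hindered benzylic carbinol merges both epimers into one ketone under near-neutral conditions, and the trans arrangement at C2/C3 is the thermodynamically preferred one.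

Step 16
Reactants: 24 1-[2,4-bis(methoxymethoxy)phenyl]-3-[(2S,3S)-3-[2,4-bis(methoxymethoxy)benzoyl]-2-[4-(methoxymethoxy)phenyl]-2,3-dihydro-1-benzofuran-5-yl]propan-1-one
Product: 25 1-(2,4-dihydroxyphenyl)-3-[(2S,3S)-3-(2,4-dihydroxybenzoyl)-2-(4-hydroxyphenyl)-2,3-dihydro-1-benzofuran-5-yl]propan-1-one (CNP0136359.1)
Conditions: conc. HCl (a few equiv), MeOH–THF, 40 °C, stopped at full conversion
Reagents that add atoms: none
Why: Acid-catalysed acetal exchange (MOM cleavage) passes all five CH2 units to methanol; the C3 acyl group disfavours ionisation of C2–O1, and any enolisation at C3 returns to the trans isomer under the control of the untouched C2.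

Compound list
1 | methyl glycolate | COC(=O)CO | starting material
2 | methyl 2-[(triisopropylsilyl)oxy]acetate | COC(=O)CO[Si](C(C)C)(C(C)C)C(C)C | intermediate
3 | 1-[(triisopropylsilyl)oxy]-4-(trimethylsilyl)but-3-yn-2-one | C[Si](C)(C)C#CC(=O)CO[Si](C(C)C)(C(C)C)C(C)C | intermediate
4 | (S)-1-[(triisopropylsilyl)oxy]-4-(trimethylsilyl)but-3-yn-2-ol | C[Si](C)(C)C#C[C@@H](CO[Si](C(C)C)(C(C)C)C(C)C)O | intermediate
5 | (S)-1-[(triisopropylsilyl)oxy]-4-(trimethylsilyl)but-3-yn-2-yl methanesulfonate | C[Si](C)(C)C#C[C@@H](CO[Si](C(C)C)(C(C)C)C(C)C)OS(C)(=O)=O | intermediate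
6 | 4-hydroxybenzaldehyde | O=Cc1ccc(O)cc1 | starting material
7 | 4-(methoxymethoxy)benzaldehyde | COCOc1ccc(C=O)cc1 | intermediate
8 | (P)-[4-(triisopropylsilyloxy)-1-(trimethylsilyl)buta-1,2-dien-1-yl]zinc methanesulfonate (not isolated) | CS(=O)(=O)O[Zn]C([Si](C)(C)C)=[C@@]=C([H])CO[Si](C(C)C)(C(C)C)C(C)C | intermediate
9 | (1S,2R)-1-[4-(methoxymethoxy)phenyl]-2-{[(triisopropylsilyl)oxy]methyl}-4-(trimethylsilyl)but-3-yn-1-ol (anti) | C[Si](C)(C)C#C[C@H](CO[Si](C(C)C)(C(C)C)C(C)C)[C@@H](c1ccc(OCOC)cc1)O | intermediate
10 | (E)-1,2-dichlorovinyl ether of 9 (not isolated) | C[Si](C)(C)C#C[C@H](CO[Si](C(C)C)(C(C)C)C(C)C)[C@@H](c1ccc(OCOC)cc1)O/C(Cl)=C\Cl | intermediate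
11 | lithium alkoxyacetylide derived from 10 (not isolated) | C[Si](C)(C)C#C[C@H](CO[Si](C(C)C)(C(C)C)C(C)C)[C@@H](c1ccc(OCOC)cc1)OC#C[Li] | intermediate
12 | triethyl[({(1S,2R)-1-[4-(methoxymethoxy)phenyl]-2-{[(triisopropylsilyl)oxy]methyl}-4-(trimethylsilyl)but-3-yn-1-yl}oxy)ethynyl]silane | C[Si](C)(C)C#C[C@H](CO[Si](C(C)C)(C(C)C)C(C)C)[C@@H](c1ccc(OCOC)cc1)OC#C[Si](CC)(CC)CC | intermediate
13 | triethyl[({(1S,2R)-1-[4-(methoxymethoxy)phenyl]-2-{[(triisopropylsilyl)oxy]methyl}but-3-yn-1-yl}oxy)ethynyl]silane (anti 1,6-diyne, key-step precursor) | C#C[C@H](CO[Si](C(C)C)(C(C)C)C(C)C)[C@@H](c1ccc(OCOC)cc1)OC#C[Si](CC)(CC)CC | intermediate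
14 | pent-4-ynoic acid | C#CCCC(=O)O | starting material
15 | 1-(1H-imidazol-1-yl)pent-4-yn-1-one (not isolated) | C#CCCC(=O)n1ccnc1 | intermediate
16 | N-methoxy-N-methylpent-4-ynamide | C#CCCC(=O)N(C)OC | intermediate
17 | N-methoxy-3-[(2S,3R)-2-[4-(methoxymethoxy)phenyl]-7-(triethylsilyl)-3-{[(triisopropylsilyl)oxy]methyl}-2,3-dihydro-1-benzofuran-5-yl]-N-methylpropanamide (trans, key-step product) | CON(C)C(=O)CCc1cc([Si](CC)(CC)CC)c2c(c1)[C@H](CO[Si](C(C)C)(C(C)C)C(C)C)[C@@H](c1ccc(OCOC)cc1)O2 | intermediate
18 | 3-[(2S,3R)-3-(hydroxymethyl)-2-[4-(methoxymethoxy)phenyl]-2,3-dihydro-1-benzofuran-5-yl]-N-methoxy-N-methylpropanamide | CON(C)C(=O)CCc1ccc2c(c1)[C@H](CO)[C@@H](c1ccc(OCOC)cc1)O2 | intermediate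
19 | 3-[(2S,3S)-3-formyl-2-[4-(methoxymethoxy)phenyl]-2,3-dihydro-1-benzofuran-5-yl]-N-methoxy-N-methylpropanamide | CON(C)C(=O)CCc1ccc2c(c1)[C@H](C=O)[C@@H](c1ccc(OCOC)cc1)O2 | intermediate
20 | 4-bromoresorcinol | Oc1ccc(Br)c(O)c1 | starting material
21 | 1-bromo-2,4-bis(methoxymethoxy)benzene | COCOc1ccc(Br)c(OCOC)c1 | intermediate
22 | [2,4-bis(methoxymethoxy)phenyl]lithium (not isolated) | COCOc1ccc([Li])c(OCOC)c1 | intermediate
23 | 1-[2,4-bis(methoxymethoxy)phenyl]-3-[(2S,3R)-3-{[2,4-bis(methoxymethoxy)phenyl](hydroxy)methyl}-2-[4-(methoxymethoxy)phenyl]-2,3-dihydro-1-benzofuran-5-yl]propan-1-one (both carbinol epimers) | COCOc1ccc(C(=O)CCc2ccc3c(c2)[C@H](C(O)c2ccc(OCOC)cc2OCOC)[C@@H](c2ccc(OCOC)cc2)O3)c(OCOC)c1 | intermediate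
24 | 1-[2,4-bis(methoxymethoxy)phenyl]-3-[(2S,3S)-3-[2,4-bis(methoxymethoxy)benzoyl]-2-[4-(methoxymethoxy)phenyl]-2,3-dihydro-1-benzofuran-5-yl]propan-1-one | COCOc1ccc(C(=O)CCc2ccc3c(c2)[C@H](C(=O)c2ccc(OCOC)cc2OCOC)[C@@H](c2ccc(OCOC)cc2)O3)c(OCOC)c1 | intermediate
25 | 1-(2,4-dihydroxyphenyl)-3-[(2S,3S)-3-(2,4-dihydroxybenzoyl)-2-(4-hydroxyphenyl)-2,3-dihydro-1-benzofuran-5-yl]propan-1-one | O=C(CCc1ccc2c(c1)[C@H](C(=O)c1ccc(O)cc1O)[C@@H](c1ccc(O)cc1)O2)c1ccc(O)cc1O | target

Total step count: 16. Longest linear sequence: 13 steps (steps 1–4, 6–8, 10–12, 14–16, from 1 to 25).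

Steps most likely to fail

Step 10.
- What may go wrong: oxidative coupling may be slow for a diyne that pairs a donor-substituted, silyl-capped alkyne with a crowded tether. Self-coupling through the free alkyne terminus could then take over. So could breakdown of the ynol ether (retro-ene loss of a ketene, [3,3] shift into the electron-rich aryl ring, hydration) or imperfect orientation of the monoalkyne.
- Fallback (from 9, back at 18): the benzo ring is still made last, but by an intramolecular inverse-electron-demand Diels–Alder reaction of a pyridazine. This is a known entry to 2,3-dihydrobenzofurans in which the tether fixes the regiochemistry and no silicon is needed. Carbonate methanolysis of 9 should give the terminal alkynol F1. Separately, Negishi coupling of 3,6-dichloropyridazine with commercial (3-ethoxy-3-oxopropyl)zinc bromide [Pd(PPh3)4, THF] should give ethyl 3-(6-chloropyridazin-3-yl)propanoate F2. Me3Al/MeNHOMe·HCl should convert this into the chloropyridazine Weinreb amide F3. The sodium alkoxide of F1 (NaH, THF) should displace chloride from F3 (SNAr) to give the pyridazinyl ether F4. Heating in 1,3,5-triisopropylbenzene (about 200 °C) should bring the alkyne across C3/C6 of the diazine with loss of nitrogen, giving the 7-unsubstituted dihydrobenzofuran silyl ether F5. TBAF at rt then gives 18.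

Step 7.
- What may go wrong: the potassium alkoxide may attack the alkynyl trimethylsilyl group of a second molecule. Capture of dichloroacetylene by the hindered secondary alkoxide may be incomplete. Butyllithium may metalate H–C3, or the benzylic ynol ether may rearrange during work-up.
- Fallback (from 9, back at 12): the alkoxide stage is avoided altogether. Formylation of 9 (acetic formic anhydride, pyridine, 0 °C) should give the formate F6. Dichloro-olefination of the formyl C=O (PPh3, CCl4, THF, 60 °C), a known reaction of formates, should give the 2,2-dichlorovinyl ether F7. n-BuLi (2.2 equiv, −78 °C) then effects elimination and Cl/Li exchange to the same acetylide 11, and Et3SiCl gives 12.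

Step 11.
- What may go wrong: the aryl–silicon bond may be cleaved incompletely, because fluoride attacks a triethylsilyl group on an electron-rich arene only slowly. The Weinreb amide may also degrade under base at the temperature then required.
- Fallback (from 17, back at 18): silicon is displaced by an electrophile instead of being attacked by a nucleophile. ICl (CH2Cl2, −78 °C) should effect ipso-iododesilylation at C7 to give the 7-iodide F8. C7 is the only free position of that ring activated by O1, and it is further favoured by the β-silicon effect. Hydrogenolysis of the C–I bond (H2, Pd/C, Et3N, EtOAc) should give the 7-unsubstituted dihydrobenzofuran silyl ether F5, and TBAF at rt gives 18.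

Further compounds
F1 | step 10 | (1S,2R)-1-[4-(methoxymethoxy)phenyl]-2-{[(triisopropylsilyl)oxy]methyl}but-3-yn-1-ol | C#C[C@H](CO[Si](C(C)C)(C(C)C)C(C)C)[C@@H](c1ccc(OCOC)cc1)O
F2 | step 10 | ethyl 3-(6-chloropyridazin-3-yl)propanoate | CCOC(=O)CCc1ccc(Cl)nn1
F3 | step 10 | 3-(6-chloropyridazin-3-yl)-N-methoxy-N-methylpropanamide | CON(C)C(=O)CCc1ccc(Cl)nn1
F4 | step 10 | N-methoxy-3-[6-({(1S,2R)-1-[4-(methoxymethoxy)phenyl]-2-{[(triisopropylsilyl)oxy]methyl}but-3-yn-1-yl}oxy)pyridazin-3-yl]-N-methylpropanamide | C#C[C@H](CO[Si](C(C)C)(C(C)C)C(C)C)[C@@H](c1ccc(OCOC)cc1)Oc1ccc(CCC(=O)N(C)OC)nn1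
F5 | step 10 | N-methoxy-3-[(2S,3R)-2-[4-(methoxymethoxy)phenyl]-3-{[(triisopropylsilyl)oxy]methyl}-2,3-dihydro-1-benzofuran-5-yl]-N-methylpropanamide | CON(C)C(=O)CCc1ccc2c(c1)[C@H](CO[Si](C(C)C)(C(C)C)C(C)C)[C@@H](c1ccc(OCOC)cc1)O2
F6 | step 7 | (1S,2R)-1-[4-(methoxymethoxy)phenyl]-2-{[(triisopropylsilyl)oxy]methyl}-4-(trimethylsilyl)but-3-yn-1-yl formate | C[Si](C)(C)C#C[C@H](CO[Si](C(C)C)(C(C)C)C(C)C)[C@@H](c1ccc(OCOC)cc1)OC=O
F7 | step 7 | 2,2-dichlorovinyl ether of 9 | C[Si](C)(C)C#C[C@H](CO[Si](C(C)C)(C(C)C)C(C)C)[C@@H](c1ccc(OCOC)cc1)OC=C(Cl)Cl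
F8 | step 11 | 3-[(2S,3R)-7-iodo-2-[4-(methoxymethoxy)phenyl]-3-{[(triisopropylsilyl)oxy]methyl}-2,3-dihydro-1-benzofuran-5-yl]-N-methoxy-N-methylpropanamide | CON(C)C(=O)CCc1cc(I)c2c(c1)[C@H](CO[Si](C(C)C)(C(C)C)C(C)C)[C@@H](c1ccc(OCOC)cc1)O2
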